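**Retrosynthetic overview**
1. Planaic acid is a depside. Ring A (2,4-dimethoxy-6-pentylbenzoyl) is esterified to O4 of ring B (C1 CO2H, C2 OMe, C3 H, C4 O-acyl, C5 H, C6 pentyl). The last disconnections are a benzyl ester on the C1 carboxyl and the ArC(=O)–O4 bond.
2. The plan rests on ring B: a methyl ether on C2 and an oxygen that must be free on C4 sit either side of C3–H, with the carboxyl on C1 and the pentyl chain on C6.
3. C2–C3–C4–C5 is read as a butadiene with two methoxy groups on C2 and a silyloxy group on C4, and C6–C1 as an oct-2-ynoate. A Diels–Alder reaction makes C1–C2 and C5–C6, and loss of methanol and silicon gives the 2-methoxy-4-hydroxybenzoate.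
4. Ring B is the only ring built. Ring A is bought as 1,3-dimethoxy-5-pentylbenzene and gains its carboxyl carbon by formylation and oxidation.
5. Order: diene (three steps) and ynoate (one step), then ring B, depside ester, hydrogenolysis.

Key step: step 5

Remark: the target has no stereocentre and no stereogenic double bond, so no SMILES needs a stereodescriptor. Transient compounds that could exist as E/Z isomers or racemates (9, F2, F3, F4) converge on one product whatever their configuration.

**Route**

Step 1
Reactants: 1 hept-1-yne; 2 benzyl chloroformate
Product: 4 benzyl oct-2-ynoate, via lithium hept-1-ynide 3 (not isolated)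
Conditions: n-BuLi (1.05 equiv), THF, −78 °C, 30 min; then 2 (1.1 equiv), −78 °C to 0 °C
Reagents that add atoms: none
Why: Deprotonation of the terminal alkyne and C-acylation of the lithium acetylide with a chloroformate is the standard alkynoate synthesis, and the low temperature keeps the product ester from a second acetylide attack.

Step 2
Reactants: 5 acetyl chloride; 6 1,1-dichloroethene
Product: 8 4,4-dichlorobut-3-en-2-one, via 4,4,4-trichlorobutan-2-one 7 (not isolated)
Conditions: AlCl3 (1.0 equiv), CH2Cl2, 0 °C to rt; ice/dil. HCl quench; steam distillation, then distillation under reduced pressure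
Reagents that add atoms: none
Why: In this aliphatic Friedel–Crafts acylation of an alkene (Darzens–Nenitzescu type) the acylium ion attacks the CH2 end to give the chlorine-stabilised cation, chloride capture gives 7, and loss of HCl on steam distillation gives the conjugated dichlorovinyl ketone.

Step 3
Reactants: 8 4,4-dichlorobut-3-en-2-one
Product: 10 4,4-dimethoxybut-3-en-2-one, via 4-chloro-4-methoxybut-3-en-2-one 9 (not isolated)
Conditions: NaOMe (2.1 equiv), MeOH, 0 °C to reflux; filter, concentrate, distil under reduced pressure (no aqueous work-up)
Reagents that add atoms: sodium methoxide (NaOMe), [Na+].[O-]C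
Why: Two successive conjugate addition–elimination events (nucleophilic vinylic substitution) at the β-carbon exchange both chlorides for methoxide, with the acetyl group serving as the activating acceptor.

Step 4
Reactants: 10 4,4-dimethoxybut-3-en-2-one
Product: 11 1,1-dimethoxy-3-(trimethylsilyloxy)buta-1,3-diene
Conditions: TMSCl (1.5 equiv), Et3N (2 equiv), ZnCl2 (cat.), toluene, rt to 40 °C; filter under Ar, distil under reduced pressure, use at once
Reagents that add atoms: chlorotrimethylsilane (TMSCl), C[Si](C)(C)Cl
Why: This is soft enolisation and O-silylation of a methyl ketone, and because the CH3 group is the only enolisable position, the cross-conjugated 2-silyloxydiene is the only silyl enol ether that can form.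

Step 5
Reactants: 11 1,1-dimethoxy-3-(trimethylsilyloxy)buta-1,3-diene; 4 benzyl oct-2-ynoate
Product: 14 benzyl 4-hydroxy-2-methoxy-6-pentylbenzoate, via cyclohexa-1,4-diene cycloadduct 12 (not isolated), via aryl trimethylsilyl ether 13 (not isolated)
Conditions: 11 (2.5 equiv, in two portions), neat or minimal xylene, sealed tube under Ar, 130–140 °C, 24–48 h; then 1 M HCl, THF, rt
Reagents that add atoms: none
Why: This is a normal-electron-demand Diels–Alder reaction followed by aromatisation: the three oxygen donors of 11 raise its HOMO and put the largest coefficient on the unsubstituted CH2 terminus, the ester of 4 puts the largest LUMO coefficient on the pentyl-bearing β-carbon, and the two combine in a concerted but strongly asynchronous [4+2] addition in which the C5–C6 bond runs ahead of the C1–C2 bond. Ring B, the only ring closed, arises by this intermolecular [4+2] closure (diene carbons C2–C5 plus alkyne carbons C6 and C1) as the cyclohexa-1,4-diene 12, whose C2 is a dimethyl acetal carbon. At the reaction temperature 12 should lose methanol by 1,4-elimination across C2 and the doubly allylic C5–H2, driven by the gain of aromaticity, to give aryl silyl ether 13, and dilute acid then cleaves the O–Si bond to free the C4 phenol. The closest known reaction type is the cycloaddition of 1,1-dialkoxy-3-silyloxybutadienes and related 1-alkoxy-3-silyloxydienes to acetylenic esters, which gives resorcylate esters; β-alkyl ynoates belong to this class but need heat and an excess of diene. The only selectivity needed is regiochemical, and the matched polarity secures it by placing the acetal carbon beside the ester-bearing carbon, hence methoxy on C2 and silyloxy on C4, whereas the reverse orientation would pair like-polarised termini. No stereocentre is formed, and the two oxygens emerge differentiated because one keeps its methyl group while the other carries only a labile silyl group.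

Step 6
Reactants: 15 1,3-dimethoxy-5-pentylbenzene
Product: 17 2,4-dimethoxy-6-pentylbenzaldehyde, via aryl iminium chloride 16 (not isolated)
Conditions: POCl3 (1.5 equiv), DMF, 0 °C to 60 °C; then ice–water
Reagents that add atoms: N,N-dimethylformamide, CN(C)C=O; water, O
Why: In this Vilsmeier–Haack formylation the chloroiminium ion attacks the ring position that is para to one methoxy and ortho to the other rather than the site between the two methoxy groups, and water hydrolyses iminium salt 16 to the aldehyde.

Step 7
Reactants: 17 2,4-dimethoxy-6-pentylbenzaldehyde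
Product: 18 2,4-dimethoxy-6-pentylbenzoic acid
Conditions: NaClO2 (2 equiv), NaH2PO4, 2-methylbut-2-ene (excess), t-BuOH/H2O, rt
Reagents that add atoms: sodium chlorite (NaClO2), [Na+].[O-]Cl=O
Why: In this Pinnick oxidation chlorous acid adds to the aldehyde and fragments to the carboxylic acid, while 2-methylbut-2-ene traps the hypochlorous acid that would otherwise chlorinate the electron-rich ring A.

Step 8
Reactants: 18 2,4-dimethoxy-6-pentylbenzoic acid
Product: 19 2,4-dimethoxy-6-pentylbenzoyl chloride
Conditions: (COCl)2 (1.5 equiv), DMF (cat.), CH2Cl2, 0 °C to rt; evaporate, use crude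
Reagents that add atoms: oxalyl chloride, O=C(Cl)C(=O)Cl
Why: Acid chloride formation with oxalyl chloride under DMF catalysis (Vilsmeier-type activation) is mild and non-Lewis-acidic, so the aryl methyl ethers are left untouched.

Step 9
Reactants: 14 benzyl 4-hydroxy-2-methoxy-6-pentylbenzoate; 19 2,4-dimethoxy-6-pentylbenzoyl chloride
Product: 20 benzyl 4-[(2,4-dimethoxy-6-pentylbenzoyl)oxy]-2-methoxy-6-pentylbenzoate
Conditions: Et3N (2 equiv), 4-(dimethylamino)pyridine (DMAP, 0.2 equiv), CH2Cl2, 0 °C to rt (reflux if slow)
Reagents that add atoms: none
Why: This is base-mediated O-acylation of a phenol by an acid chloride under nucleophilic catalysis (Einhorn-type acylation), in which the C4 hydroxyl is the only free nucleophile, is easily deprotonated thanks to the para ester, and the benzyl ester masks the C1 carboxyl.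

Step 10
Reactants: 20 benzyl 4-[(2,4-dimethoxy-6-pentylbenzoyl)oxy]-2-methoxy-6-pentylbenzoate
Product: 21 planaic acid, 4-[(2,4-dimethoxy-6-pentylbenzoyl)oxy]-2-methoxy-6-pentylbenzoic acid
Conditions: H2 (1 atm), Pd/C (10 wt%), EtOAc, rt
Reagents that add atoms: none
Why: Catalytic hydrogenolysis cleaves only the benzylic C–O bond, and the depside aryl ester, the methyl ethers and both arenes are inert to one atmosphere of hydrogen at room temperature.

**Compound list**
1 | hept-1-yne | CCCCCC#C | starting material
2 | benzyl chloroformate | O=C(Cl)OCc1ccccc1 | starting material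
3 | lithium hept-1-ynide | [Li]C#CCCCCC | intermediate
4 | benzyl oct-2-ynoate | CCCCCC#CC(=O)OCc1ccccc1 | intermediate
5 | acetyl chloride | CC(=O)Cl | starting material
6 | 1,1-dichloroethene | C=C(Cl)Cl | starting material
7 | 4,4,4-trichlorobutan-2-one | CC(=O)CC(Cl)(Cl)Cl | intermediate
8 | 4,4-dichlorobut-3-en-2-one | CC(=O)C=C(Cl)Cl | intermediate
9 | 4-chloro-4-methoxybut-3-en-2-one (geometry undefined) | CC(=O)C=C(Cl)OC | intermediate
10 | 4,4-dimethoxybut-3-en-2-one | CC(=O)C=C(OC)OC | intermediate
11 | 1,1-dimethoxy-3-(trimethylsilyloxy)buta-1,3-diene | COC(OC)=CC(=C)O[Si](C)(C)C | intermediate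
12 | benzyl 6,6-dimethoxy-2-pentyl-4-(trimethylsilyloxy)cyclohexa-1,4-diene-1-carboxylate | COC1(OC)C=C(O[Si](C)(C)C)CC(CCCCC)=C1C(=O)OCc1ccccc1 | intermediate
13 | benzyl 2-methoxy-6-pentyl-4-(trimethylsilyloxy)benzoate | CCCCCc1cc(O[Si](C)(C)C)cc(OC)c1C(=O)OCc1ccccc1 | intermediate
14 | benzyl 4-hydroxy-2-methoxy-6-pentylbenzoate | CCCCCc1cc(O)cc(OC)c1C(=O)OCc1ccccc1 | intermediate
15 | 1,3-dimethoxy-5-pentylbenzene | CCCCCc1cc(OC)cc(OC)c1 | starting material
16 | [(2,4-dimethoxy-6-pentylphenyl)methylidene]dimethylammonium chloride | CCCCCc1cc(OC)cc(OC)c1C=[N+](C)C.[Cl-] | intermediate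
17 | 2,4-dimethoxy-6-pentylbenzaldehyde | CCCCCc1cc(OC)cc(OC)c1C=O | intermediate
18 | 2,4-dimethoxy-6-pentylbenzoic acid | CCCCCc1cc(OC)cc(OC)c1C(=O)O | intermediate
19 | 2,4-dimethoxy-6-pentylbenzoyl chloride | CCCCCc1cc(OC)cc(OC)c1C(=O)Cl | intermediate
20 | benzyl 4-[(2,4-dimethoxy-6-pentylbenzoyl)oxy]-2-methoxy-6-pentylbenzoate | CCCCCc1cc(OC(=O)c2c(CCCCC)cc(OC)cc2OC)cc(OC)c1C(=O)OCc1ccccc1 | intermediate
21 | planaic acid | CCCCCc1cc(OC(=O)c2c(CCCCC)cc(OC)cc2OC)cc(OC)c1C(=O)O | target

**Step count**
Total steps: 10.
Longest linear sequence: 6 steps (2, 3, 4, 5, 9, 10).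

**Steps most likely to fail**

Step 5.
- Risk: the β-pentyl group slows the cycloaddition. Thermal silyl migration in diene 11, and its protonolysis by the methanol that aromatisation releases, may then outrun ring formation.
- Fallback: keep the diene and the same two ring bonds, but replace the alkyne by its allene isomer, a clearly more reactive dienophile. The fallback sets out from 11.
- Hexanoyl chloride and Et3N in CH2Cl2 generate butylketene F1. A Wittig reaction with benzyl (triphenylphosphoranylidene)acetate traps it as benzyl octa-2,3-dienoate F2.
- Diene 11 should add across the C2=C3 bond of F2 (toluene, 80–110 °C) with the same polarity, its CH2 terminus going to the central allene carbon. This gives benzyl 2,2-dimethoxy-6-pentylidene-4-(trimethylsilyloxy)cyclohex-3-ene-1-carboxylate F3.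
- Loss of methanol gives benzyl 2-methoxy-6-pentylidene-4-(trimethylsilyloxy)cyclohexa-1,3-diene-1-carboxylate F4. A prototropic shift then moves its exocyclic double bond into the ring.
- The fallback comes back to the route at 13, which the same acid work-up turns into 14.

Step 9.
- Risk: acyl transfer to the weakly nucleophilic phenol may stall. The carbonyl group of 19 is shielded by two ortho substituents and deactivated by two methoxy donors, so the acid chloride would merely hydrolyse on work-up.
- Fallback: use those same features in an acylium-type activation under acidic conditions. It sets out from acid 18, and step 8 is skipped.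
- Trifluoroacetic anhydride in dry toluene at rt converts 18 into 2,4-dimethoxy-6-pentylbenzoic trifluoroacetic anhydride F5. This should ionise readily toward the linear, donor-stabilised aroyl cation and acylate the C4 hydroxyl of 14.
- The fallback comes back to the route at 20.

Step 7.
- Risk: oxidation of the di-ortho-substituted aldehyde may be slow enough for hypochlorous acid to escape the scavenger and chlorinate the free positions of ring A.
- Fallback: bring in the carboxyl carbon as CO2, so that no oxidant is needed. It sets out from 15, and steps 6 and 7 are skipped.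
- N-Bromosuccinimide in MeCN at 0 °C should brominate the same ortho/para-activated position to give 2-bromo-1,5-dimethoxy-3-pentylbenzene F6.
- Halogen–metal exchange with n-BuLi in THF at −78 °C gives (2,4-dimethoxy-6-pentylphenyl)lithium F7, and dry CO2 gives lithium 2,4-dimethoxy-6-pentylbenzoate F8.
- Acidification with dilute HCl comes back to the route at 18.

**Further compounds**
F1 | step 5 | butylketene (hex-1-en-1-one) | CCCCC=C=O
F2 | step 5 | benzyl octa-2,3-dienoate (racemic) | CCCCC=C=CC(=O)OCc1ccccc1
F3 | step 5 | benzyl 2,2-dimethoxy-6-pentylidene-4-(trimethylsilyloxy)cyclohex-3-ene-1-carboxylate (racemic, alkene geometry undefined) | COC1(OC)C=C(O[Si](C)(C)C)CC(=CCCCC)C1C(=O)OCc1ccccc1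
F4 | step 5 | benzyl 2-methoxy-6-pentylidene-4-(trimethylsilyloxy)cyclohexa-1,3-diene-1-carboxylate (alkene geometry undefined) | COC1=C(C(=O)OCc2ccccc2)C(=CCCCC)CC(O[Si](C)(C)C)=C1
F5 | step 9 | 2,4-dimethoxy-6-pentylbenzoic trifluoroacetic anhydride | CCCCCc1cc(OC)cc(OC)c1C(=O)OC(=O)C(F)(F)F
F6 | step 7 | 2-bromo-1,5-dimethoxy-3-pentylbenzene | CCCCCc1cc(OC)cc(OC)c1Br
F7 | step 7 | (2,4-dimethoxy-6-pentylphenyl)lithium | CCCCCc1cc(OC)cc(OC)c1[Li]
F8 | step 7 | lithium 2,4-dimethoxy-6-pentylbenzoate | CCCCCc1cc(OC)cc(OC)c1C(=O)[O-].[Li+]
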